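The runs are simulated from invented constants; noise was put on by code.

Target cannot pass what the reagent can pay for where each target costs one reagent.

all flasks: free catalyst 100 µM
- summer: starting material 0.020 M; reagent 0.016 M; temperature 40 °C; the very flask that is asked about, followed so far
- dawn: starting material 0.010 M; reagent 0.016 M; temperature 46 °C; run made earlier
- flask: starting material 0.020 M; reagent 0.0160 M; temperature 40 °C; time 8.0 d

| run | time / h | target / % | starting material / % |
|---|---|---|---|
| summer | 10.0 | 46.3 | 53.3 |
| summer | 30.0 | 78.4 | 21.5 |
| summer | 48.0 | 79.7 | 19.9 |
| summer | 72.0 | 79.3 | 19.7 |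
| summer | 120 | 80.1 | 19.2 |
| dawn | 1.50 | 21.0 | 78.4 |
| dawn | 3.00 | 39.7 | 59.4 |
| dawn | 6.00 | 66.9 | 33.0 |
| dawn | 12.0 | 93.4 | 7.6 |
| dawn | 20.0 | 99.7 | 0.4 |

(each reading ± 0.5 percentage points)

- alder: change nothing and wait 8.0 d more
- ash: at 8.0 d add reagent, 50.0 % of the amount charged, then wait 8.0 d
- larch: at 8.0 d take out 90 % of the by-product then present, then wait 8.0 d
- birch: at 8.0 d add free catalyst, 100 % of the amount charged, then wait 8.0 d
- cedar: at 8.0 d raise the temperature by 10 K, then wait 8.0 d

- target, in percent of the starting material first charged, at 8.0 d
- which option adds most target ("none" when 2 percentage points or less is all one gets) (alder / ash / larch / birch / cedar / none)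
- target present, in percent of the starting material first charged, after ash
- target present, in percent of the starting material first charged, after larch

- what is added takes up no volume worth counting

Minutes of the meeting on the summer flask, which is the flask asked about.

The first speaker took equal charges as the zero of the scale, since there reagent and starting material end together. She proposed the ceiling, the reagent charge as a fraction of the starting material charge, 80.0 %, with reagent as the limiting reagent. Its complement, the share unpaid, is 20.0 %.

A second speaker read the summer run: at 48.0 h target stood at 79.7 % and starting material at 19.9 %, and at 120 h target read 80.1 %, flat within the scatter of 0.5 percentage points.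

An objector said a reverse reaction or a dying catalyst fits such a plateau too. The first speaker answered with the dawn run, where reagent stood at 160 % of the starting material and target read 99.7 % at 20.0 h, above the last summer reading. Dawn ran at 46 °C against 40 °C, so the point on the catalyst stayed open.

The meeting's own reckoning was 80.0 % now and after larch, since larch adds no reagent. Ash adds reagent worth 40.0 % of the starting material charge, more than the gap, so the meeting reckoned target at 100 % after ash. At the pace read between 10.0 h and 30.0 h the gap takes about 12.5 h, far less than the 8.0 d allowed, if the catalyst still works.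

The forecaster tabled 79.8 % (79.2 % to 80.3 %), ash as best, 99.3 % after ash (96.5 % to 100 %) and 80.2 % after larch (79.4 % to 81.2 %), noting that the plateau “matches the reagent charge exactly”. On ash this differs slightly from the meeting's figure.

The flask gives 80.0 % at 8.0 d, on the ceiling; ash brings 20 points and reaches 100 %, while larch stays at 80.0 %.

    starting material + free catalyst ⇌ catalyst intermediate A (K = 140 L mol⁻¹, k = 1.00 L mol⁻¹ s⁻¹, Ea = 46.0 kJ mol⁻¹, ΔH = −7.00 kJ mol⁻¹)
    reagent + catalyst intermediate A → catalyst intermediate B (k = 1.40 L mol⁻¹ s⁻¹, Ea = 65.0 kJ mol⁻¹)
    catalyst intermediate B → by-product + catalyst intermediate C (k = 0.0250 s⁻¹, Ea = 90.0 kJ mol⁻¹)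
    catalyst intermediate C → catalyst intermediate D (k = 0.0190 s⁻¹, Ea = 77.0 kJ mol⁻¹)
    catalyst intermediate D → free catalyst + target (k = 0.00780 s⁻¹, Ea = 86.0 kJ mol⁻¹)
    (constants at 40 °C)

A neighbour flask with 0.0040 M of reagent has a ceiling of 20.0 % and gives 20.0 %, with 79.7 % as starting material. The flask itself is at rest: its reagent stands at 0 % of its charge at 192 h, and target already stands at 80.0 % at 96.0 h. Ten times the time leaves target where it was: at 1920 h target is 80.0 %, starting material 19.8 %, and catalyst intermediate A holds 35.7 % of the catalyst.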